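**Retrosynthetic overview**
- The last bond made is O1–C2 of ring C (a C–O bond). It comes from isomerising a 2-cinnamoyl-3,5,6-trimethoxy-1,4-benzoquinone. The quinone oxygen next to the acyl group becomes O1, the para oxygen becomes 6-OH, and the quinone supplies the oxidation level of C2=C3.
- That quinone comes from the 2',5'-dihydroxychalcone by a two-electron oxidation. The chalcone Cα=Cβ bond comes from a Claisen–Schmidt condensation.
- The ketone half, 2,5-dihydroxy-3,4,6-trimethoxyacetophenone, comes from 2-hydroxy-3,4,6-trimethoxyacetophenone by para C–H hydroxylation (the C6–O bond, Elbs oxidation).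
- The aldehyde half is 2-hydroxy-6-methoxybenzaldehyde, carried as its MOM ether. The MOM group is lost in the acid quench of the last step.
- Ring order: rings A and B are bought. Ring C is the only ring formed and is closed last.

Assumption: the target has no stereocentre and its C2–C1' axis is not configurationally stable, so it is made as the one achiral compound; the acetophenone and the aldehyde are taken as catalogue items.

**Step 1**
Reactants: 1 1-(2-hydroxy-3,4,6-trimethoxyphenyl)ethan-1-one
Product: 3 1-(2,5-dihydroxy-3,4,6-trimethoxyphenyl)ethan-1-one, via aryl sulfate potassium salt 2 (not isolated)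
Conditions: K2S2O8 (1.1 equiv), 10% aq NaOH, 15 °C to rt, 24 h; acidify to pH 4–5, extract unreacted 1 (Et2O); then conc. HCl, N2, 90 °C, 30 min
Reagents that add atoms: potassium peroxodisulfate, [K+].[K+].[O-]S(=O)(=O)OOS(=O)(=O)[O-]
Why: Elbs persulfate oxidation, in which the phenoxide of 1 attacks the peroxide oxygen through C5 (para to the OH and the only free ring position) to give sulfate 2, which acid hydrolyses to the hydroquinone; no stereocentre is formed.

**Step 2**
Reactants: 4 2-hydroxy-6-methoxybenzaldehyde
Product: 5 2-methoxy-6-(methoxymethoxy)benzaldehyde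
Conditions: MOMCl (1.5 equiv), K2CO3 (2.5 equiv), acetone, 0 °C to rt, 6 h
Reagents that add atoms: chloromethyl methyl ether (MOMCl), COCCl
Why: Williamson-type O-alkylation of the phenoxide with the activated α-chloro ether gives a base-stable acetal, which keeps ring B from becoming a deactivating phenoxide in steps 3 and 4; no stereocentre is formed.

**Step 3**
Reactants: 3 1-(2,5-dihydroxy-3,4,6-trimethoxyphenyl)ethan-1-one; 5 2-methoxy-6-(methoxymethoxy)benzaldehyde
Product: 7 (E)-1-(2,5-dihydroxy-3,4,6-trimethoxyphenyl)-3-[2-methoxy-6-(methoxymethoxy)phenyl]prop-2-en-1-one, via aldol adduct 6 (not isolated)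
Conditions: KOH (12 equiv, 50% aq), degassed MeOH, Ar, rt, 48 h; then AcOH to pH 5, 0 °C
Reagents that add atoms: none
Why: Claisen–Schmidt condensation, in which the non-enolisable aldehyde 5 takes the methyl ketone enolate and E1cB loss of water from racemic 6 removes its stereocentre and gives the more stable E-alkene, the MOM ether being base-stable and the hydroquinone protected by exclusion of O2.

**Step 4**
Reactants: 7 (E)-1-(2,5-dihydroxy-3,4,6-trimethoxyphenyl)-3-[2-methoxy-6-(methoxymethoxy)phenyl]prop-2-en-1-one
Product: 12 6,2'-dihydroxy-5,7,8,6'-tetramethoxyflavone, via quinone chalcone 8 (not isolated), via methanol adduct 9 (not isolated), via methoxy enone hydroquinone 10 (not isolated), via MOM flavone 11 (not isolated)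
Conditions: Ag2O (1.2 equiv), Na2SO4, CH2Cl2, rt, 30 min, filter (Celite), evaporate; NaOMe (1.5 equiv), dry degassed MeOH, Ar, dark, 0 °C to rt, 2–6 h; then HCl (3 M in MeOH), 45 °C, 2 h
Reagents that add atoms: none
Why: Proposed new method: redox-relay cycloisomerisation of a 2-cinnamoyl-1,4-benzoquinone to a 6-hydroxyflavone; Ag2O removes two electrons from the most easily oxidised site (the known hydroquinone-to-acylquinone oxidation) to give 8, an isomer of 11; methoxide adds reversibly to the enone β-carbon to give 9, and its attack at the quinone C–OMe carbons only swaps OMe for OMe, so it is degenerate in MeOH; enolisation of 9 and loss of the benzylic C–H, now vinylogously acidic, push the electron pair into the quinone and give the aromatic hydroquinone β-methoxy enone 10 (estimated 12–14 kcal/mol downhill, and an intramolecular hydride shift from the benzylic ether C–H to the neighbouring quinone oxygen would reach the same point); the phenoxide ortho to the acyl group then closes ring C by 6-endo addition–elimination at C2, forming O1–C2 and giving methanol back, while the para quinone oxygen ends as 6-OH; the acid quench cleaves the MOM acetal without touching the aryl methyl ethers; the closest known reaction types are the base-induced isomerisation of prenylquinones to 6-hydroxy-2H-chromenes (ubiquinone to ubichromenol), the internal-redox tautomerisation of (1-hydroxyalkyl)quinones to acylhydroquinones, and the cyclisation of 2-hydroxyaryl β-alkoxy or β-amino enones to chromones; the stereocentre of racemic 9 is lost and none remains in 12.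

**Compound list**
1 | 1-(2-hydroxy-3,4,6-trimethoxyphenyl)ethan-1-one | CC(=O)c1c(O)c(OC)c(OC)cc1OC | starting material
2 | potassium 3-acetyl-4-hydroxy-2,5,6-trimethoxyphenyl sulfate (not isolated) | CC(=O)c1c(O)c(OC)c(OC)c(OS(=O)(=O)[O-])c1OC.[K+] | intermediate
3 | 1-(2,5-dihydroxy-3,4,6-trimethoxyphenyl)ethan-1-one | CC(=O)c1c(O)c(OC)c(OC)c(O)c1OC | intermediate
4 | 2-hydroxy-6-methoxybenzaldehyde | COc1cccc(O)c1C=O | starting material
5 | 2-methoxy-6-(methoxymethoxy)benzaldehyde | COCOc1cccc(OC)c1C=O | intermediate
6 | 1-(2,5-dihydroxy-3,4,6-trimethoxyphenyl)-3-hydroxy-3-[2-methoxy-6-(methoxymethoxy)phenyl]propan-1-one (racemic, not isolated) | COCOc1cccc(OC)c1C(O)CC(=O)c1c(O)c(OC)c(OC)c(O)c1OC | intermediate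
7 | (E)-1-(2,5-dihydroxy-3,4,6-trimethoxyphenyl)-3-[2-methoxy-6-(methoxymethoxy)phenyl]prop-2-en-1-one | COCOc1cccc(OC)c1/C=C/C(=O)c1c(O)c(OC)c(OC)c(O)c1OC | intermediate
8 | 2-{(2E)-3-[2-methoxy-6-(methoxymethoxy)phenyl]prop-2-enoyl}-3,5,6-trimethoxycyclohexa-2,5-diene-1,4-dione (not isolated) | COCOc1cccc(OC)c1/C=C/C(=O)C1=C(OC)C(=O)C(OC)=C(OC)C1=O | intermediate
9 | 2-{3-methoxy-3-[2-methoxy-6-(methoxymethoxy)phenyl]propanoyl}-3,5,6-trimethoxycyclohexa-2,5-diene-1,4-dione (racemic, not isolated) | COCOc1cccc(OC)c1C(OC)CC(=O)C1=C(OC)C(=O)C(OC)=C(OC)C1=O | intermediate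
10 | 1-(2,5-dihydroxy-3,4,6-trimethoxyphenyl)-3-methoxy-3-[2-methoxy-6-(methoxymethoxy)phenyl]prop-2-en-1-one (alkene geometry not fixed, not isolated) | COCOc1cccc(OC)c1C(OC)=CC(=O)c1c(O)c(OC)c(OC)c(O)c1OC | intermediate
11 | 6-hydroxy-5,7,8-trimethoxy-2-[2-methoxy-6-(methoxymethoxy)phenyl]-4H-chromen-4-one (not isolated) | COCOc1cccc(OC)c1-c1cc(=O)c2c(OC)c(O)c(OC)c(OC)c2o1 | intermediate
12 | 6-hydroxy-2-(2-hydroxy-6-methoxyphenyl)-5,7,8-trimethoxy-4H-chromen-4-one (6,2'-dihydroxy-5,7,8,6'-tetramethoxyflavone, achiral) | COc1cccc(O)c1-c1cc(=O)c2c(OC)c(O)c(OC)c(OC)c2o1 | target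

**Step count**
- Total step count: 4.
- Longest linear sequence: 3 (1 to 3 to 7 to 12).

**Steps most likely to fail**

Step 4 (the proposed new step). Adduct 9 may only revert to 8 without losing its benzylic hydrogen, or the quinone may degrade in base.
- The fallback uses known chemistry. It sets out from 7 and replaces the internal oxidant with ring closure first and an external oxidant second.
- NaOAc in refluxing EtOH under Ar closes ring C by oxa-Michael addition. This gives racemic 6-hydroxy-5,7,8-trimethoxy-2-[2-methoxy-6-(methoxymethoxy)phenyl]chroman-4-one F1.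
- Catalytic I2 in DMSO at 110 °C, the classical flavanone dehydrogenation, then converts F1 into the flavone.
- The route is rejoined at 11, which receives the HCl/MeOH treatment of step 4.

Step 3. The polyanion of hydroquinone 3 may enolise slowly and is air-sensitive in strong base.
- The fallback reverses the order of C–C and C–O bond formation. It sets out from 1 and 5.
- KOH/MeOH condensation of the monophenol gives (E)-1-(2-hydroxy-3,4,6-trimethoxyphenyl)-3-[2-methoxy-6-(methoxymethoxy)phenyl]prop-2-en-1-one F2.
- The only free phenol in F2 is then oxidised at its open para position by Teuber oxidation with (KSO3)2NO in KH2PO4-buffered aqueous acetone.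
- The route is rejoined at 8, and step 1 is no longer needed.

Step 1. Elbs oxidations usually stop at 30–45% yield with recovered starting material.
- The fallback sets out from 1 and goes through the quinone oxidation level.
- PhI(OAc)2 (2.2 equiv) in MeCN–H2O at 0 °C gives 2-acetyl-3,5,6-trimethoxycyclohexa-2,5-diene-1,4-dione F3.
- F3 is reduced with Na2S2O4 in Et2O–H2O.
- The route is rejoined at 3.

**Further compounds**
F1 | step 4 | rac-6-hydroxy-5,7,8-trimethoxy-2-[2-methoxy-6-(methoxymethoxy)phenyl]chroman-4-one | COCOc1cccc(OC)c1C1CC(=O)c2c(OC)c(O)c(OC)c(OC)c2O1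
F2 | step 3 | (E)-1-(2-hydroxy-3,4,6-trimethoxyphenyl)-3-[2-methoxy-6-(methoxymethoxy)phenyl]prop-2-en-1-one | COCOc1cccc(OC)c1/C=C/C(=O)c1c(O)c(OC)c(OC)cc1OC
F3 | step 1 | 2-acetyl-3,5,6-trimethoxycyclohexa-2,5-diene-1,4-dione | CC(=O)C1=C(OC)C(=O)C(OC)=C(OC)C1=O
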